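## The problem

Target **12** is a cyclobutane whose four ring carbons carry, in strict alternation, two 3,4-dimethoxyphenyl groups (ring carbons a and c) and two carbonyl groups (ring carbons b and d), each carbonyl being part of an N-acyl-5,6-dihydropyridin-2(1H)-one imide. The relative configuration is 1α,2α,3β,4β: the aryl groups are trans to each other across the ring, so are the acyl groups, and every acyl group is cis to one aryl neighbour and trans to the other. The molecule has a centre of symmetry and is achiral, so only relative configuration has to be controlled. Mutual control among the four stereocentres is poor: a vicinal substituent can steer a new group trans to itself, but every ring carbon here needs one cis and one trans neighbour, and the transannular relationship gives only a weak bias, so the ring is best obtained with its configuration in place. The imides are the fragile part: they are acyl donors towards hydroxide, alkoxides and amines, their C=C bonds accept soft nucleophiles, and the ring C–H next to each imide carbonyl is acidic, so that base would epimerise carbons b or d out of the centrosymmetric series. The aryl-bearing carbons cannot be corrected by epimerisation, so their configuration must be right when the C–aryl bonds are made. The enabling feature is the disposition of the exocyclic carbonyl carbons on b and d, trans to each other and each cis to one neighbouring ring carbon. If carbons a and c are read as former carboxyl carbons, this is the carbonyl arrangement of cis,trans,cis-cyclobutane-1,2,3,4-tetracarboxylic dianhydride **1**, in which the cis pairs d/a and b/c are each tied into one anhydride ring; the ring and its four stereocentres can then be bought, and the lactam nitrogen can open the anhydrides to make both imide C–N bonds.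

## Retrosynthesis

**12 ⇒ 7 + 10.** The two C(sp3)–C(aryl) bonds are cut first, giving the bis(N-acyloxyphthalimide) **7** and two molecules of (3,4-dimethoxyphenyl)zinc chloride **10**. This cut turns all four ring substituents into carboxyl derivatives, the oxidation pattern of a purchasable ring, and keeps the imides as the tags that tell the two pairs of carboxyl carbons apart. Cutting ring bonds instead would reopen the head-to-tail and anti questions. The forward reaction, a nickel-catalysed decarboxylative arylation, must tolerate two imides and give the trans-diaryl isomer. The stereochemical demand is smaller than it looks. The configuration of the carbon arylated first is immaterial, because both epimers of the mono-arylated ester **11** give the same radical at the remaining carboxyl carbon (once that carbon is planar the two are related by a twofold rotation). Only the capture of this second radical decides between **12** and its cis-diaryl isomer. There the two flanking imide-bearing carbons present their substituents to opposite faces, and the face that carries the transannular aryl group as well as one imide is the more hindered, so arylnickel should bond trans to the first aryl group.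

**7 ⇒ 5 + 6.** The two ester C–O bonds are cut, back to diacid **5** and N-hydroxyphthalimide **6**. The phthalimide ester is preferred to other radical precursors because it forms under neutral carbodiimide conditions that the imides tolerate. Epimerisation at the ester-bearing carbons would not matter, since these centres are erased in the arylation.

**10 ⇒ 8.** The C–Zn bond is traced through the Grignard reagent **9** to commercial 4-bromo-1,2-dimethoxybenzene **8**. A zinc reagent is chosen because its low basicity and nucleophilicity suit a partner that carries imides and enones.

**5 ⇒ 1 + 2.** Both imide C–N bonds are cut, returning the ring to dianhydride **1** and two molecules of 5,6-dihydropyridin-2(1H)-one **2**, which reacts as its lithium salt **3**. This cut is preferred to making the imides from separately activated acids because each ring-opening does three things at once: it forms a C–N bond, frees the carboxyl group that will become an aryl group, and places that group cis to the new imide. The simplification is complete, as both precursors are commercial and **1** already holds all four stereocentres. The forward reaction must open each anhydride once, acylate nitrogen, leave the stereocentres alone, and open the second anhydride (in the mono-opened intermediate **4**) at the carbonyl on the carbon 1,3 to the first imide. The substrate does not secure the last point, so the plan accepts a separation of two regioisomers at this first step, where only inexpensive material is lost.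

## Roads not taken

**Alternative 1:** The cut is one ring C–C bond, between an aryl-bearing carbon and the neighbouring carbon that carries a silyl-protected hydroxymethyl group, in a ring whose other acyl carbon is replaced by boron. In the forward sense a copper boryl species, formed from a monovalent copper alkoxide and a diboron reagent, adds syn across the (E)-styrene of the open-chain mesylate **A2**. The benzylic C–Cu bond then displaces the secondary mesylate with inversion to give the cyclobutylboronate **A1**.
- Merits: every stereocentre is assigned by a stereospecific event and the four substituents stay differentiated, which would suit congeners with two different aryl groups. There is neither a statistical regiochemical step nor a radical at a ring carbon. In both respects this road is better than the plan adopted.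
- Weak points: the symmetry of **12** is not used. **A2** has two stereocentres and a defined alkene and needs several steps itself. The four-membered closure onto a secondary mesylate with a benzylic β-hydrogen competes with elimination, and the alkene face that is attacked rests on substrate control. Afterwards the C–B bond must be homologated by one carbon and oxidised, the silyl ether removed, the alcohol oxidised, and both imides formed.
- Comparison: well over ten steps against four. The plan adopted sets brevity and a purchased ring against the greater certainty and flexibility of **A1**.

**Alternative 2:** The ring is bought and the arenes are built. The cut goes through both aromatic rings, back to the bis[(E)-2-nitrovinyl]cyclobutane diester **A4** and two molecules of 2,3-dimethoxybuta-1,3-diene **A5**. Two thermal [4+2] cycloadditions give the bis(nitrocyclohexene) **A3**; loss of nitrous acid and dehydrogenation would then aromatise both rings.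
- Merits: all four ring stereocentres are purchased and the aryl-bearing carbons are never planarised, so the trans-diaryl relationship is not at risk. This is an advantage over the plan adopted, where it hangs on one radical capture. The electron-rich diene and the nitroalkene are well-matched partners.
- Weak points: **A4** requires the same differentiation of two pairs of carboxyl carbons, only moved earlier, followed by reduction to the aldehyde level and nitroaldol condensation on a configurationally labile centre. The aromatisation needs base and oxidant on a ring with acidic C–H bonds next to esters. Ester hydrolysis and imide formation still follow.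
- Comparison: about twice the length, and four C–C bonds are built only to make arenes that can be bought as an aryl bromide. The plan adopted answers with one catalytic C–aryl step, at the price of its stereochemical exposure.

**Alternative 3:** The cut is the two ring bonds C3–C4' and C4–C3' of two molecules of 6,7-dimethoxycoumarin **A7**. Triplet-sensitised [2+2] photocycloaddition in the anti head-to-tail sense gives the dilactone **A6**.
- Merits: one step forms the ring, both aryl–C bonds, both acyl–C bonds and all four stereocentres, with each lactone enforcing a cis aryl/acyl pair. The lactones could be opened by the lactam anion **3** just as the anhydrides of **1** are. If **A6** were available selectively this would be the shortest and stereochemically safest road, better than the plan adopted on both counts.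
- Weak points: sensitised coumarin dimerisation favours head-to-head dimers, so the anti head-to-tail isomer must be selected from up to four. Each lactone opening frees a phenol placed for re-lactonisation with expulsion of the lactam, so it must be sulfonylated at once. The two phenolic oxygens then have to be reduced away in the presence of two enones.
- Comparison: the plan adopted also has a selection problem, but between two isomers instead of four, and it needs no photochemistry and no deoxygenation.

Key step: step 1

## Route

Assumption: the stereodescriptors of the target express relative configuration only; the compound is centrosymmetric and achiral, so no absolute stereocontrol is planned.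

Step 1
Reactants: 1 cis,trans,cis-cyclobutane-1,2,3,4-tetracarboxylic dianhydride; 2 5,6-dihydropyridin-2(1H)-one (two molecules)
Product: 5 (1α,2α,3β,4β)-2,4-bis(2-oxo-5,6-dihydropyridine-1(2H)-carbonyl)cyclobutane-1,3-dicarboxylic acid (centrosymmetric regioisomer), via lithium lactamide 3 (not isolated), via mono-opened lithium carboxylate 4 (not isolated)
Conditions: 2 (2.2 equiv), LiN(SiMe3)2 (2.1 equiv), THF, −78 °C; cannulated onto 1 (1.0 equiv) suspended in THF, −78 → −40 °C; cold 1 M HCl; fractional crystallisation
Reagents that add atoms: none
Why: Ring-opening N-acylation of a lactam anion by a cyclic anhydride, the known route to N-acyl lactam and N-acyl oxazolidinone half-acids from succinic-type anhydrides. The N-lithiated lactam 3 adds to one anhydride carbonyl, the tetrahedral intermediate expels the neighbouring carboxylate, and the imide C–N bond forms as the ring opens; the same event on the remaining anhydride of 4 gives the dicarboxylate of 5. No ring is closed (two five-membered anhydride rings are opened) and no stereocentre is created: all four come from 1, and a cis-fused anhydride cannot epimerise while it is intact. After opening, the low temperature, the slight excess of lactam over silylamide and the adjacent carboxylate charge keep the C–H next to the imide from being removed. One addition per anhydride is secured by the carboxylate, which is inert to 3. Acylation at nitrogen is the normal course for lithium lactamides with hard acyl electrophiles. The selectivity that the substrate does not secure is regiochemical: in 4 the carbonyl on the carbon 1,3 to the first imide (wanted) and the one 1,2 to it are not strongly distinguished, so both regioisomers are expected. The centrosymmetric one is to be separated by crystallisation, the loss falling on two inexpensive commercial inputs.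

Step 2
Reactants: 5 (1α,2α,3β,4β)-2,4-bis(2-oxo-5,6-dihydropyridine-1(2H)-carbonyl)cyclobutane-1,3-dicarboxylic acid; 6 N-hydroxyphthalimide (two molecules)
Product: 7 bis(1,3-dioxoisoindolin-2-yl) (1α,2α,3β,4β)-2,4-bis(2-oxo-5,6-dihydropyridine-1(2H)-carbonyl)cyclobutane-1,3-dicarboxylate
Conditions: 6 (2.4 equiv), N,N'-diisopropylcarbodiimide (2.4 equiv), DMAP (0.1 equiv), CH2Cl2/THF, 0 °C → rt
Reagents that add atoms: none
Why: Carbodiimide-mediated (Steglich-type) esterification of a carboxylic acid with an N-hydroxyimide; the neutral, room-temperature conditions should leave imides, enones and the imide-bearing stereocentres untouched, and epimerisation next to the new esters would be without consequence because those carbons are planarised in step 4.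

Step 3
Reactants: 8 4-bromo-1,2-dimethoxybenzene
Product: 10 (3,4-dimethoxyphenyl)zinc chloride (titrated THF solution containing LiCl), via aryl Grignard reagent 9 (not isolated)
Conditions: Mg turnings, LiCl, THF, rt; then ZnCl2 (1.0 M in THF), 0 °C → rt
Reagents that add atoms: zinc chloride, Cl[Zn]Cl
Why: Grignard formation by magnesium insertion into an electron-rich aryl bromide, followed by transmetalation to zinc; the methoxy groups are inert and the arylzinc chloride is stable in THF.

Step 4
Reactants: 7 bis(1,3-dioxoisoindolin-2-yl) (1α,2α,3β,4β)-2,4-bis(2-oxo-5,6-dihydropyridine-1(2H)-carbonyl)cyclobutane-1,3-dicarboxylate; 10 (3,4-dimethoxyphenyl)zinc chloride (two molecules)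
Product: 12 1,1'-[(1α,2α,3β,4β)-2,4-bis(3,4-dimethoxyphenyl)cyclobutane-1,3-dicarbonyl]bis(5,6-dihydropyridin-2(1H)-one) (CNP0199212.1), via mono-arylated phthalimide ester 11 (not isolated)
Conditions: 10 (3 equiv per ester, slow addition), NiCl2(dme) (20 mol % per ester), 4,4'-di-tert-butyl-2,2'-bipyridine (40 mol % per ester), THF/DMF, rt
Reagents that add atoms: none
Why: Nickel-catalysed decarboxylative Negishi-type arylation of secondary redox-active esters: electron transfer from low-valent nickel to each phthalimide ester releases CO2 and a cyclobutyl radical, which is captured by arylnickel and coupled by reductive elimination from trivalent nickel. The first C–aryl bond carries no stereochemical risk because both epimers of 11 give the same radical; at that radical the flanking imides lie on opposite faces and cancel, so the aryl group should enter on the face away from the transannular aryl group and give the trans-diaryl arrangement of 12. An arylzinc chloride at room temperature is mild enough to spare imide and enone while the catalytic cycle runs.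

## Compound list

1 | cis,trans,cis-cyclobutane-1,2,3,4-tetracarboxylic 1,2:3,4-dianhydride | O=C4OC(=O)[C@H]1[C@H](C(=O)OC5=O)[C@H]5[C@H]14 | starting material
2 | 5,6-dihydropyridin-2(1H)-one | O=C1NCCC=C1 | starting material
3 | lithium salt of 5,6-dihydropyridin-2(1H)-one (N-lithiated lactam, not isolated) | [Li+].O=C1[N-]CCC=C1 | intermediate
4 | lithium 7-(2-oxo-5,6-dihydropyridine-1(2H)-carbonyl)-2,4-dioxo-3-oxabicyclo[3.2.0]heptane-6-carboxylate, carboxylate and imide cis to each other and on the face opposite the anhydride ring (not isolated) | [Li+].[O-]C(=O)[C@H]1[C@@H]2C(=O)OC(=O)[C@@H]2[C@H]1C(=O)N1CCC=CC1=O | intermediate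
5 | (1α,2α,3β,4β)-2,4-bis(2-oxo-5,6-dihydropyridine-1(2H)-carbonyl)cyclobutane-1,3-dicarboxylic acid | OC(=O)[C@H]1[C@H](C(=O)N2CCC=CC2=O)[C@H](C(O)=O)[C@H]1C(=O)N1CCC=CC1=O | intermediate
6 | N-hydroxyphthalimide | ON1C(=O)c2ccccc2C1=O | starting material
7 | bis(1,3-dioxoisoindolin-2-yl) (1α,2α,3β,4β)-2,4-bis(2-oxo-5,6-dihydropyridine-1(2H)-carbonyl)cyclobutane-1,3-dicarboxylate | O=C(ON1C(=O)c2ccccc2C1=O)[C@H]1[C@H](C(=O)N2CCC=CC2=O)[C@H](C(=O)ON2C(=O)c3ccccc3C2=O)[C@H]1C(=O)N1CCC=CC1=O | intermediate
8 | 4-bromo-1,2-dimethoxybenzene | COc1ccc(Br)cc1OC | starting material
9 | (3,4-dimethoxyphenyl)magnesium bromide (not isolated) | COc1ccc([Mg]Br)cc1OC | intermediate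
10 | (3,4-dimethoxyphenyl)zinc chloride (THF solution) | COc1ccc([Zn]Cl)cc1OC | intermediate
11 | 1,3-dioxoisoindolin-2-yl 3-(3,4-dimethoxyphenyl)-2,4-bis(2-oxo-5,6-dihydropyridine-1(2H)-carbonyl)cyclobutane-1-carboxylate, imides trans to each other, either configuration at the aryl-bearing carbon (not isolated) | COc1ccc(cc1OC)C1[C@H](C(=O)N2CCC=CC2=O)[C@H](C(=O)ON2C(=O)c3ccccc3C2=O)[C@H]1C(=O)N1CCC=CC1=O | intermediate
12 | 1,1'-[(1α,2α,3β,4β)-2,4-bis(3,4-dimethoxyphenyl)cyclobutane-1,3-dicarbonyl]bis(5,6-dihydropyridin-2(1H)-one) | COc1ccc([C@H]2[C@H](C(=O)N3CCC=CC3=O)[C@H](c3ccc(OC)c(OC)c3)[C@H]2C(=O)N2CCC=CC2=O)cc1OC | target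

## Step count and least certain steps

Total: 4 steps. Longest linear sequence: 3 steps (1, 2, 4); step 3 is a one-step branch.

**Step 1 (key step).** The most likely failure is lack of regiocontrol in the second ring-opening, with a large share of material going to the 1,2-diimide series and the two diacids possibly resisting separation by crystallisation. Precipitation of the lithium carboxylate 4 before the second opening, and acyl transfer from an imide back to its cis carboxyl group on acidification, are further risks.

Fallback, setting out from 1 and returning at 5: 1 is opened with KOtBu (THF, 0 °C), and the centrosymmetric (1α,2α,3β,4β)-2,4-bis(tert-butoxycarbonyl)cyclobutane-1,3-dicarboxylic acid F1 is separated from its regioisomer as a robust ester acid. Cyanuric fluoride and pyridine in CH2Cl2 convert it into the bis(acyl fluoride) F2; an acyl fluoride, unlike an acyl chloride, tolerates a neighbouring tert-butyl ester. F2 acylates two equivalents of 3 at −78 °C to give the di-tert-butyl ester bis-imide F3, and CF3CO2H in CH2Cl2 frees 5 without base. This does not remove the statistical opening; it moves the separation to a stage where it is easy and forms the C–N bonds by ordinary acyl substitution.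

**Step 4.** Three processes threaten this step:
- nickel-catalysed conjugate arylation of the enones, or acyl substitution by the arylzinc reagent at an imide or at the activated ester;
- insufficient facial discrimination in the capture of the second cyclobutyl radical, which would give the cis-diaryl isomer, with no way to correct it afterwards;
- reduction of the radical to C–H.

Fallback, setting out from 8 and returning at 12: a Heck reaction of 8 with acrylic acid (Pd(OAc)2, P(o-tol)3, Et3N, DMF, 100 °C) gives (E)-3-(3,4-dimethoxyphenyl)prop-2-enoic acid F4. Irradiation of its crystals in a head-to-tail packed form should give, by topochemical [2+2] photodimerisation, (1α,2α,3β,4β)-2,4-bis(3,4-dimethoxyphenyl)cyclobutane-1,3-dicarboxylic acid F5, with the configuration fixed by the lattice. Oxalyl chloride with catalytic DMF gives the dicarbonyl dichloride F6, which acylates two equivalents of 3 (THF, −78 °C) to give 12. This sets the aryl-bearing carbons without a radical and forms the imides last; it depends on obtaining the photoreactive crystal form.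

**Step 2.** Incomplete double esterification of a sparingly soluble diacid, loss of a lactam by acyl transfer to the activated neighbouring carboxyl group, and hydrolysis of the activated esters during purification are the likely failures.

Fallback, setting out from 5 and returning at 12 without passing 7: metallaphotoredox decarboxylative arylation of the free diacid with 8 (NiCl2(dme), 4,4'-di-tert-butyl-2,2'-bipyridine, Ir[dF(CF3)ppy]2(dtbbpy)PF6, Cs2CO3, DMF, blue light, rt). The carboxylate is oxidised by the excited photocatalyst and loses CO2, and the same cyclobutyl radical is captured by arylnickel formed by oxidative addition of 8, so no activated ester is needed. The stereochemical argument of step 4 applies unchanged.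

## Further compounds

F1 | step 1 | (1α,2α,3β,4β)-2,4-bis(tert-butoxycarbonyl)cyclobutane-1,3-dicarboxylic acid | OC(=O)[C@H]1[C@H](C(=O)OC(C)(C)C)[C@H](C(O)=O)[C@H]1C(=O)OC(C)(C)C
F2 | step 1 | di-tert-butyl (1α,2α,3β,4β)-2,4-bis(fluorocarbonyl)cyclobutane-1,3-dicarboxylate | O=C(F)[C@H]1[C@H](C(=O)OC(C)(C)C)[C@H](C(F)=O)[C@H]1C(=O)OC(C)(C)C
F3 | step 1 | di-tert-butyl (1α,2α,3β,4β)-2,4-bis(2-oxo-5,6-dihydropyridine-1(2H)-carbonyl)cyclobutane-1,3-dicarboxylate | O=C(N1CCC=CC1=O)[C@H]1[C@H](C(=O)OC(C)(C)C)[C@H](C(=O)N2CCC=CC2=O)[C@H]1C(=O)OC(C)(C)C
F0 | step 2 | none | none
F4 | step 4 | (E)-3-(3,4-dimethoxyphenyl)prop-2-enoic acid | COc1ccc(/C=C/C(O)=O)cc1OC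
F5 | step 4 | (1α,2α,3β,4β)-2,4-bis(3,4-dimethoxyphenyl)cyclobutane-1,3-dicarboxylic acid | COc1ccc([C@H]2[C@H](C(O)=O)[C@H](c3ccc(OC)c(OC)c3)[C@H]2C(O)=O)cc1OC
F6 | step 4 | (1α,2α,3β,4β)-2,4-bis(3,4-dimethoxyphenyl)cyclobutane-1,3-dicarbonyl dichloride | COc1ccc([C@H]2[C@H](C(Cl)=O)[C@H](c3ccc(OC)c(OC)c3)[C@H]2C(Cl)=O)cc1OC
A1 | alternative 1 | pinacol [2,4-bis(3,4-dimethoxyphenyl)-3-(triisopropylsilyloxymethyl)cyclobutyl]boronate | COc1ccc(cc1OC)[C@H]1[C@H](CO[Si](C(C)C)(C(C)C)C(C)C)[C@H](c2ccc(OC)c(OC)c2)[C@H]1B1OC(C)(C)C(C)(C)O1
A2 | alternative 1 | (E)-3,5-bis(3,4-dimethoxyphenyl)-1-(triisopropylsilyloxy)pent-4-en-2-yl methanesulfonate | CC(C)[Si](OC[C@H](OS(C)(=O)=O)[C@H](c1ccc(OC)c(OC)c1)/C=C/c1ccc(OC)c(OC)c1)(C(C)C)C(C)C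
A3 | alternative 2 | dimethyl 2,4-bis(3,4-dimethoxy-6-nitrocyclohex-3-en-1-yl)cyclobutane-1,3-dicarboxylate, cyclohexene centres undefined | COC1=C(OC)CC([N+](=O)[O-])C(C1)[C@H]1[C@H](C(=O)OC)[C@H](C2CC(OC)=C(OC)CC2[N+](=O)[O-])[C@H]1C(=O)OC
A4 | alternative 2 | dimethyl (1α,2α,3β,4β)-2,4-bis[(E)-2-nitrovinyl]cyclobutane-1,3-dicarboxylate | [O-][N+](=O)/C=C/[C@H]1[C@H](C(=O)OC)[C@H](/C=C/[N+](=O)[O-])[C@H]1C(=O)OC
A5 | alternative 2 | 2,3-dimethoxybuta-1,3-diene | COC(=C)C(=C)OC
A6 | alternative 3 | anti head-to-tail cyclodimer of 6,7-dimethoxycoumarin | O=C4Oc5cc(OC)c(OC)cc5[C@H]1[C@H](C(=O)Oc6cc(OC)c(OC)cc67)[C@H]7[C@H]14
A7 | alternative 3 | 6,7-dimethoxycoumarin | COc1cc2ccc(=O)oc2cc1OC
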